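## The problem

Compound 13 is an isochroman-1-one. A six-membered lactone, ring B (C1, O2, C3, C4, C4a, C8a), is fused to a benzene ring, ring A, at the adjacent carbons C4a and C8a. Ring A is substituted everywhere except C7 and carries free hydroxyl groups at C5, C6 and C8, an electron-rich, oxidation-prone pattern that must be masked for most of the route. Ring B holds both stereocenters in a trans relationship: C3 (S), bearing O2 and a methyl ester, and the benzylic C4 (R), bearing the side chain. A group entering at C4 of a ring that already contains C3 should come in on the face away from the C3 ester, so C3 can control C4 and only C3 needs an outside source of chirality. The side chain is a fumaric acid unit bound to C4 through one alkene carbon, with a methyl ester on that carbon and the free acid on the other (E). The four carboxyl carbons therefore exist as one lactone, two methyl esters and one acid, and they must be kept apart. C3–H is alpha to an ester, and C4–H is benzylic, allylic and beta to the lactone oxygen, so base threatens epimerisation, double-bond migration and ring-opening β-elimination once the side chain is on; the end game should be acidic or neutral. The feature that allows a short route is the ring junction: C8a is para to the C6 oxygen and ortho to the C8 oxygen, which is where a 1,2,4-trialkoxybenzene takes up iodine; C4a is then the only C–H ortho to that iodine; and what must be added across these two carbons (C4, C3 with its ester, O2, and C1) is a glycidic ester plus one molecule of CO.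

## Retrosynthesis

**13 ⇒ 12 (release of phenols and acid).** Three aryl O–H bonds and the acid O–H bond are traced back to three O–CH3 bonds and one O–C(CH3)3 bond in the tri-O-methyl tert-butyl ester 12. Methyl ethers are preferred over benzyl, isopropyl or acetal groups because those offer weak C–H bonds to a bromine atom in the radical step before. The tert-butyl ester keeps the far carboxyl distinct from the two methyl esters. The forward reaction must cleave four O–alkyl bonds with a Lewis acid and leave two methyl esters, the lactone and the alkene alone.

**12 ⇒ 11 + 10 (C4–side chain bond).** The C4–C(alkene) bond is cut to the benzylic bromide 11 and tert-butyl methyl bromofumarate 10. C4 has no acidifying group other than the arene, so enolate chemistry is not available. A C4 radical joined to an alkenyl–nickel species makes this C(sp3)–C(sp2) bond without a polar bias and brings in the whole side chain, with geometry and ester pattern already fixed in a small molecule. Compound 11 has one stereocenter that matters (C3) and 10 has none. The forward step must form the bond trans to the C3 ester and keep the fumarate geometry.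

**11 ⇒ 5 (C4–Br).** Removing bromine leaves the lactone 5. C4 is the only benzylic carbon, so hydrogen abstraction needs no directing element. The demand is chemoselectivity against ionic bromination of ring A at C7.

**10 ⇒ 7 + 8 through 9; 7 ⇒ 6 (bromofumarate).** The C=C bond of 10 is cut in the Wittig sense to tert-butyl glyoxylate 7 and the bromo ylide 9, made in the flask from the commercial ylide 8. Bromine and the methyl ester arrive on the same carbon, so the position of bromine is fixed. Bromination–dehydrobromination of a mixed fumarate, or HBr addition to a mixed acetylenedicarboxylate, would not fix it. Glyoxylate 7 comes from di-tert-butyl L-tartrate 6 by glycol cleavage.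

**5 ⇒ 2 + 3 + 4 (ring B).** Three bonds are cut at once, C4a–C4, C8a–C1 and C1–O2, giving 1-iodo-2,4,5-trimethoxybenzene 2, methyl (S)-glycidate 3 and carbon monoxide 4. Compared with stepwise homologation of a benzoic acid, this uses both adjacent ring positions in one catalytic cycle and needs no directing group that must later be removed. C3 is a bought stereocenter whose C–O bond is never broken. This is the largest simplification of the route: a bicyclic, stereodefined lactone becomes a monocyclic aryl iodide and two commodity reagents. The forward reaction must alkylate the ortho C–H with the CH2 of the epoxide before anything happens at the C–I carbon, then carbonylate and close the ring through the alkoxide.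

**2 ⇒ 1 (aryl iodide).** The C–I bond is cut to 1,2,4-trimethoxybenzene 1. The carbon para to one methoxy group and ortho to another is the most nucleophilic unhindered site, so electrophilic iodination should give 2 directly.

## Roads not taken

**Alternative 1:** The cut is C3–C4 and O2–C1. The benzylfumarate A2 has C1 and the C8 oxygen tied up as a benzodioxinone on its arene. It would be converted in the flask into its silyl dienol ether A3, which adds through C4 to methyl glyoxylate A4 held by Cu(OTf)2 and a chiral bis(oxazoline). Fluoride then frees the C3 alkoxide, which opens the dioxinone and closes ring B to give A1.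
- Merits: both stereocenters are set in one catalytic step, the side chain is complete before ring closure, and no radical bromination of an electron-rich arene or cross-electrophile coupling is needed. In these respects it is the better plan.
- Weak points: the donor is an electron-poor, cross-conjugated dienolate. It must react at C4 and not alpha to the tert-butyl ester, with the right syn/anti sense, the right absolute sense and the right geometry of the re-formed double bond. These four selectivities rest on one untested catalyst–substrate pairing.
- Further weak points: A2 is a pentasubstituted arene that needs several steps, and the benzyl ethers of A1 cannot be removed by hydrogenolysis without losing the alkene, so a Lewis acid is needed at the end anyway.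
- Comparison: the chosen plan offers a bought C3 stereocenter, a single relative stereochemical question (C4 against C3), and a ring-forming step that starts from a one-step aryl iodide.

**Alternative 2:** The cut is C5–C4a and C8–C8a of ring A. A (4+2) cycloaddition of the bis(trimethylsilyloxy)diene A6 with dimethyl penta-2,3-dienedioate A7, then loss of Me3SiOMe and a proton shift, would give the homophthalate A5.
- Merits: the benzannulation is regiochemically reliable and leaves the C5 oxygen differentiated from those at C6 and C8. It delivers C4 as a methylene acidified by both the arene and an ester, a better handle for polar C–C bond formation at C4 than anything in the chosen route.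
- Weak points: it builds the one part of the target that can be bought and forms no stereocenter. C3 is left as an ester carbon that must be reduced and extended by a carboxyl carbon before ring B can close. Both stereocenters and the whole side chain are still to come.
- Comparison: the chosen plan reaches the stereodefined lactone 5 in two steps from a commercial arene, whereas this road would still hold an achiral arene after considerably more.

**Alternative 3:** The cut is O2–C3. The trans-indanone β-keto ester A9 would be converted into A8, which is the same compound as 12, by a flavin-dependent Baeyer–Villiger monooxygenase with NADPH and O2. Oxygen would be inserted between the ketone carbon and the ester-bearing carbon.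
- Merits: the skeleton is assembled in a carbocycle whose trans relationship is under thermodynamic control through the enolisable β-keto ester. The last skeletal step is a single oxygen insertion under very mild conditions, and the late bromination and nickel coupling of the chosen route are avoided.
- Weak points: a peracid would move the electron-rich aryl group, not the ester-bearing carbon, so the regiochemistry rests entirely on an enzyme. Its acceptance of a large, hexasubstituted indanone carrying a Michael acceptor is unknown. A9 needs an enantioselective synthesis of its own, and the uncertain step falls on the most advanced intermediate.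
- Comparison: both roads meet at the same compound and share the final deprotection. The chosen plan places its risk in step 2, on material made in one step.

Key step: step 2

Remark on the chemistry: bromide 11 is taken to form as a mixture of C4 epimers; both give the same planar C4 radical in step 6, so the mixture is used as it is. Atom labels C1–C8a are those of the isochroman-1-one throughout.

Step 1
Reactants: 1 1,2,4-trimethoxybenzene
Product: 2 1-iodo-2,4,5-trimethoxybenzene
Conditions: NIS (1.05 equiv), CF3CO2H (10 mol %), MeCN, rt
Reagents that add atoms: N-iodosuccinimide, O=C1CCC(=O)N1I
Why: Electrophilic aromatic iodination; of the three free positions of 1, C5 is para to one methoxy group and ortho to another, C3 is squeezed between two methoxy groups and C6 is activated by one only, so iodine should enter at C5, the future C8a.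

Step 2
Reactants: 2 1-iodo-2,4,5-trimethoxybenzene; 3 methyl (S)-oxirane-2-carboxylate; 4 carbon monoxide
Product: 5 methyl (S)-5,6,8-trimethoxy-1-oxoisochromane-3-carboxylate
Conditions: Pd(OAc)2 (10 mol %), P(2-furyl)3 (22 mol %), norbornene (2 equiv), K2CO3 (2.5 equiv), 3 (3 equiv), CO (balloon, 1 atm), MeCN, 70 °C
Reagents that add atoms: none
Why: Proposed new method: zerovalent palladium should add to the C–I bond of 2, norbornene should insert, and carbonate-assisted palladation of the only ortho C–H (the future C4a) should give the aryl–norbornyl palladacycle of divalent palladium, which opens 3 at its unsubstituted CH2 by SN2-type oxidative addition to tetravalent palladium; aryl–alkyl reductive elimination then forms C4a–C4. With both ortho positions filled, norbornene is expelled by β-carbon elimination, CO inserts into the C8a–Pd bond, and the tethered C3 alkoxide takes the acyl group from palladium, forming C1–O2 and closing ring B by a 6-exo-trig acyl substitution that returns zerovalent palladium. The closest known reaction types are the Catellani ortho-alkylation of aryl iodides by epoxides that ends in ipso C–O closure to dihydrobenzofurans, and carbonylative ipso terminations of Catellani reactions; joining the two in one flask is what is new. No stereocenter is formed: C3 comes from 3 with its C–O bond untouched, so the S configuration is carried over. The step needs ortho alkylation before any ipso event, which the ortho methoxy group of 2 and the excess of strained norbornene should secure. It needs attack at the CH2 of the epoxide and not at the ester-bearing carbon, which sterics and the deactivating ester should secure. It needs carbonylation ahead of C–O reductive elimination, which should hold because CO insertion into an aryl–palladium bond is fast at 1 atm while C–O reductive elimination is slow with a small, weakly donating phosphine.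

Step 3
Reactants: 6 di-tert-butyl L-tartrate
Product: 7 tert-butyl glyoxylate
Conditions: H5IO6 (1.1 equiv), Et2O, rt; filtration, distillation
Reagents that add atoms: none
Why: Malaprade glycol cleavage of the vicinal diol gives two molecules of the glyoxylate per tartrate and leaves the tert-butyl esters untouched; the aldehyde is used at once because it hydrates and oligomerises on standing.

Step 4
Reactants: 8 methyl (triphenylphosphoranylidene)acetate; 7 tert-butyl glyoxylate
Product: 10 4-tert-butyl 1-methyl (Z)-2-bromobut-2-enedioate, via methyl bromo(triphenylphosphoranylidene)acetate 9 (not isolated)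
Conditions: NBS (1.0 equiv), CH2Cl2, −20 °C; then 7 (1.2 equiv), −20 °C to rt
Reagents that add atoms: N-bromosuccinimide, O=C1CCC(=O)N1Br
Why: Bromination of the stabilised ylide 8 at carbon and proton transfer to the succinimide anion should give the bromo ylide 9, whose Wittig reaction with 7 places the ylide ester trans to the aldehyde substituent, as stabilised ylides do. The two esters therefore end up trans (a bromofumarate, Z by the sequence rule), with bromine on the carbon that carries the methyl ester.

Step 5
Reactants: 5 methyl (S)-5,6,8-trimethoxy-1-oxoisochromane-3-carboxylate
Product: 11 methyl (3R,4RS)-4-bromo-5,6,8-trimethoxy-1-oxoisochromane-3-carboxylate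
Conditions: NBS (1.05 equiv), AIBN (5 mol %), PhCF3, 80 °C; used crude
Reagents that add atoms: N-bromosuccinimide, O=C1CCC(=O)N1Br
Why: Wohl–Ziegler bromination: the electrophilic bromine atom should abstract the benzylic C4–H in preference to C3–H, which is flanked by two acceptor groups, and a nonpolar solvent plus the acyl substituent on ring A are relied on to hold back ionic bromination at C7. C3 is unchanged in space; its descriptor becomes R only because bromine raises the rank of C4.

Step 6
Reactants: 11 methyl (3R,4RS)-4-bromo-5,6,8-trimethoxy-1-oxoisochromane-3-carboxylate; 10 4-tert-butyl 1-methyl (Z)-2-bromobut-2-enedioate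
Product: 12 4-tert-butyl 1-methyl (E)-2-[(3S,4R)-5,6,8-trimethoxy-3-(methoxycarbonyl)-1-oxoisochroman-4-yl]but-2-enedioate
Conditions: NiBr2·glyme (10 mol %), 4,4'-di-tert-butyl-2,2'-bipyridine (12 mol %), Mn (3 equiv), 10 (1.5 equiv), DMA, 0 °C
Reagents that add atoms: none
Why: Nickel-catalysed reductive cross-electrophile coupling of a secondary benzylic bromide with an alkenyl bromide: low-valent nickel inserts into the C–Br bond of the electron-poor alkene 10 with retention of geometry, captures the C4 radical formed from 11 by bromine abstraction, and reductive elimination from trivalent nickel forms the C4–alkene bond. The planar C4 radical forgets the configuration of 11 and should be captured on the face away from the C3 ester, which sets C4 as R, trans to C3. The alkene descriptor changes from Z to E only because C4 replaces bromine in the ranking.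

Step 7
Reactants: 12 4-tert-butyl 1-methyl (E)-2-[(3S,4R)-5,6,8-trimethoxy-3-(methoxycarbonyl)-1-oxoisochroman-4-yl]but-2-enedioate
Product: 13 (E)-4-methoxy-4-oxo-3-[(3S,4R)-5,6,8-trihydroxy-3-(methoxycarbonyl)-1-oxoisochroman-4-yl]but-2-enoic acid
Conditions: BBr3 (8 equiv), CH2Cl2, −78 to 0 °C; then H2O, 0 °C
Reagents that add atoms: none
Why: Lewis acid dealkylation: BBr3 should cleave the three aryl methyl ethers through aryloxyboranes and the tert-butyl ester by loss of the tert-butyl cation. The two methyl esters and the lactone have far less basic oxygen atoms and should survive at or below 0 °C, and the acidic medium leaves the base-labile C3–H and C4–H alone.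

**Compound list**

1 | 1,2,4-trimethoxybenzene | COc1ccc(OC)c(OC)c1 | starting material
2 | 1-iodo-2,4,5-trimethoxybenzene | COc1cc(OC)c(OC)cc1I | intermediate
3 | methyl (S)-oxirane-2-carboxylate | COC(=O)[C@@H]1CO1 | starting material
4 | carbon monoxide | [C-]#[O+] | starting material
5 | methyl (S)-5,6,8-trimethoxy-1-oxoisochromane-3-carboxylate | COC(=O)[C@@H]1Cc2c(OC)c(OC)cc(OC)c2C(=O)O1 | intermediate
6 | di-tert-butyl L-tartrate, (2R,3R) | CC(C)(C)OC(=O)[C@H](O)[C@@H](O)C(=O)OC(C)(C)C | starting material
7 | tert-butyl glyoxylate | CC(C)(C)OC(=O)C=O | intermediate
8 | methyl (triphenylphosphoranylidene)acetate | COC(=O)C=P(c1ccccc1)(c1ccccc1)c1ccccc1 | starting material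
9 | methyl bromo(triphenylphosphoranylidene)acetate | COC(=O)C(Br)=P(c1ccccc1)(c1ccccc1)c1ccccc1 | intermediate
10 | 4-tert-butyl 1-methyl (Z)-2-bromobut-2-enedioate (tert-butyl methyl bromofumarate) | COC(=O)/C(Br)=C/C(=O)OC(C)(C)C | intermediate
11 | methyl (3R,4RS)-4-bromo-5,6,8-trimethoxy-1-oxoisochromane-3-carboxylate | COC(=O)[C@@H]1C(Br)c2c(OC)c(OC)cc(OC)c2C(=O)O1 | intermediate
12 | 4-tert-butyl 1-methyl (E)-2-[(3S,4R)-5,6,8-trimethoxy-3-(methoxycarbonyl)-1-oxoisochroman-4-yl]but-2-enedioate | COC(=O)/C(=C/C(=O)OC(C)(C)C)[C@H]1c2c(OC)c(OC)cc(OC)c2C(=O)O[C@@H]1C(=O)OC | intermediate
13 | (E)-4-methoxy-4-oxo-3-[(3S,4R)-5,6,8-trihydroxy-3-(methoxycarbonyl)-1-oxoisochroman-4-yl]but-2-enoic acid | COC(=O)/C(=C/C(=O)O)[C@H]1c2c(O)c(O)cc(O)c2C(=O)O[C@@H]1C(=O)OC | target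

**Step count and risks**

Total step count: 7. Longest linear sequence: 5 steps (steps 1, 2, 5, 6, 7, from 1 to 13); the bromofumarate branch (steps 3, 4) joins at step 6.

**Step 2 (key step, proposed new method).**
- What may go wrong: CO may insert into the first aryl–palladium bond, or into the palladacycle, before the ortho alkylation is complete. That would lead to plain carbonylation of 2 and to catalyst resting as carbonyl clusters.
- Palladation of a C–H flanked by a methoxy group may be slow. If CO is starved, C–O reductive elimination to the dihydrobenzofuran takes over. Carbonate at 70 °C may also erode the C3 configuration of the alpha-acyloxy ester.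
- Fallback (each operation is known chemistry): it sets out from 2 and comes back at 5. Iodine–magnesium exchange on 2 (i-PrMgCl·LiCl, THF) and trapping with diethylcarbamoyl chloride should give N,N-diethyl-2,4,5-trimethoxybenzamide F1. Directed ortho-metalation of F1 (s-BuLi, TMEDA, THF, −78 °C) should go to the carbon flanked by the amide and a methoxy group, the future C4a. After transmetalation with MgBr2·OEt2, CuI-catalysed opening of 3 at its CH2 should give methyl (S)-3-[2-(diethylcarbamoyl)-3,5,6-trimethoxyphenyl]-2-hydroxypropanoate F2. TsOH in warm toluene should then close ring B with loss of diethylamine to give 5. The same three bonds are formed one at a time with a stoichiometric organometallic in place of the palladium/norbornene cycle.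

**Step 6.**
- What may go wrong: reductive β-elimination across C3–C4 (bromide and the lactone carboxylate both leaving) under Mn or low-valent nickel would open ring B to a cinnamate. Loss of HBr to the isocoumarin, reduction or self-coupling of the electron-poor bromofumarate, and poor facial selectivity at C4 are the other risks.
- A cis isomer would have to be separated and not epimerised, because epimerisation at C3 would lead into the enantiomeric series.
- Fallback: it sets out from 10 and 11 and comes back at 12. Zinc dust with LiCl in THF should insert into the C–Br bond of 10 to give [(Z)-4-tert-butoxy-1-methoxy-1,4-dioxobut-2-en-2-yl]zinc bromide F3, held in the fumarate geometry by chelation to the tert-butyl ester carbonyl. A Negishi coupling of F3 with 11 under NiCl2·glyme and a pybox ligand at 0 °C then forms the C4–alkene bond through the same C4 radical. The bromide 11 no longer meets a stoichiometric reducing metal, which removes the ring-opening pathway and the self-coupling of 10.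

**Step 5.**
- What may go wrong: ionic bromination of ring A at C7, which is ortho to two methoxy groups, may compete with the radical chain. The product may also lose HBr to the isocoumarin on heating or on silica.
- Fallback: it sets out from 5 and, because it changes the phenol protection, comes back only at 13. BBr3 on 5 should give methyl (S)-5,6,8-trihydroxy-1-oxoisochromane-3-carboxylate F4. A methyl ester lost at this stage can be restored by Fischer esterification, since only one carboxyl is present. Ac2O/pyridine gives methyl (S)-5,6,8-triacetoxy-1-oxoisochromane-3-carboxylate F5, whose ring is now electron-poor, and Wohl–Ziegler bromination gives methyl (3R,4RS)-5,6,8-triacetoxy-4-bromo-1-oxoisochromane-3-carboxylate F6. F6 takes the place of 11 in the coupling with 10, and the sequence is finished as described under step 7.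

**Step 7.**
- What may go wrong: cleavage of a methyl ester alongside the ethers once the more basic oxygen atoms are used up, or acyl transfer from the side-chain methyl ester to the neighbouring C5 hydroxyl under Lewis acid. Neither can be repaired at this stage, because the three carboxyl groups could not be told apart again.
- Fallback: it sets out from 5 (through F4, F5 and F6 as above) and comes back at 13. Coupling of F6 with 10 under the conditions of step 6 should give 4-tert-butyl 1-methyl (E)-2-[(3S,4R)-5,6,8-triacetoxy-3-(methoxycarbonyl)-1-oxoisochroman-4-yl]but-2-enedioate F7. Near-neutral deacetylation (NH4OAc, aqueous MeOH, rt) should free the phenols to give 4-tert-butyl 1-methyl (E)-2-[(3S,4R)-5,6,8-trihydroxy-3-(methoxycarbonyl)-1-oxoisochroman-4-yl]but-2-enedioate F8. CF3CO2H in CH2Cl2 then removes the tert-butyl ester to give 13. No strong Lewis acid touches the molecule after the side chain is on.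

**Further compounds**

F1 | step 2 | N,N-diethyl-2,4,5-trimethoxybenzamide | CCN(CC)C(=O)c1cc(OC)c(OC)cc1OC
F2 | step 2 | methyl (S)-3-[2-(diethylcarbamoyl)-3,5,6-trimethoxyphenyl]-2-hydroxypropanoate | COC(=O)[C@@H](O)Cc1c(OC)c(OC)cc(OC)c1C(=O)N(CC)CC
F3 | step 6 | [(Z)-4-tert-butoxy-1-methoxy-1,4-dioxobut-2-en-2-yl]zinc bromide | COC(=O)/C([Zn]Br)=C/C(=O)OC(C)(C)C
F4 | step 5 | methyl (S)-5,6,8-trihydroxy-1-oxoisochromane-3-carboxylate | COC(=O)[C@@H]1Cc2c(O)c(O)cc(O)c2C(=O)O1
F5 | step 5 | methyl (S)-5,6,8-triacetoxy-1-oxoisochromane-3-carboxylate | COC(=O)[C@@H]1Cc2c(OC(C)=O)c(OC(C)=O)cc(OC(C)=O)c2C(=O)O1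
F6 | step 5 | methyl (3R,4RS)-5,6,8-triacetoxy-4-bromo-1-oxoisochromane-3-carboxylate | COC(=O)[C@@H]1C(Br)c2c(OC(C)=O)c(OC(C)=O)cc(OC(C)=O)c2C(=O)O1
F7 | step 7 | 4-tert-butyl 1-methyl (E)-2-[(3S,4R)-5,6,8-triacetoxy-3-(methoxycarbonyl)-1-oxoisochroman-4-yl]but-2-enedioate | COC(=O)/C(=C/C(=O)OC(C)(C)C)[C@H]1c2c(OC(C)=O)c(OC(C)=O)cc(OC(C)=O)c2C(=O)O[C@@H]1C(=O)OC
F8 | step 7 | 4-tert-butyl 1-methyl (E)-2-[(3S,4R)-5,6,8-trihydroxy-3-(methoxycarbonyl)-1-oxoisochroman-4-yl]but-2-enedioate | COC(=O)/C(=C/C(=O)OC(C)(C)C)[C@H]1c2c(O)c(O)cc(O)c2C(=O)O[C@@H]1C(=O)OC
A1 | alternative 1 | 4-tert-butyl 1-methyl (E)-2-[(3S,4R)-5,6-bis(benzyloxy)-8-hydroxy-3-(methoxycarbonyl)-1-oxoisochroman-4-yl]but-2-enedioate | COC(=O)/C(=C/C(=O)OC(C)(C)C)[C@H]1c2c(OCc3ccccc3)c(OCc3ccccc3)cc(O)c2C(=O)O[C@@H]1C(=O)OC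
A2 | alternative 1 | 4-tert-butyl 1-methyl (E)-2-{[6,7-bis(benzyloxy)-2,2-dimethyl-4-oxo-4H-1,3-benzodioxin-5-yl]methyl}but-2-enedioate | COC(=O)/C(Cc1c(OCc2ccccc2)c(OCc2ccccc2)cc2OC(C)(C)OC(=O)c12)=C/C(=O)OC(C)(C)C
A3 | alternative 1 | tert-butyldimethylsilyl dienol ether of A2 (alkene geometries left open) | COC(=O)C(=Cc1c(OCc2ccccc2)c(OCc2ccccc2)cc2OC(C)(C)OC(=O)c12)C=C(OC(C)(C)C)O[Si](C)(C)C(C)(C)C
A4 | alternative 1 | methyl glyoxylate | COC(=O)C=O
A5 | alternative 2 | methyl 3-(benzyloxy)-4,6-dihydroxy-2-(2-methoxy-2-oxoethyl)benzoate | COC(=O)Cc1c(OCc2ccccc2)c(O)cc(O)c1C(=O)OC
A6 | alternative 2 | 4-(benzyloxy)-1-methoxy-1,3-bis(trimethylsilyloxy)buta-1,3-diene | COC(O[Si](C)(C)C)=CC(O[Si](C)(C)C)=COCc1ccccc1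
A7 | alternative 2 | dimethyl penta-2,3-dienedioate | COC(=O)C=C=CC(=O)OC
A8 | alternative 3 | 4-tert-butyl 1-methyl (E)-2-[(3S,4R)-5,6,8-trimethoxy-3-(methoxycarbonyl)-1-oxoisochroman-4-yl]but-2-enedioate (identical with 12) | COC(=O)/C(=C/C(=O)OC(C)(C)C)[C@H]1c2c(OC)c(OC)cc(OC)c2C(=O)O[C@@H]1C(=O)OC
A9 | alternative 3 | 4-tert-butyl 1-methyl (E)-2-[(1R,2R)-4,6,7-trimethoxy-2-(methoxycarbonyl)-3-oxo-2,3-dihydro-1H-inden-1-yl]but-2-enedioate | COC(=O)/C(=C/C(=O)OC(C)(C)C)[C@H]1c2c(OC)c(OC)cc(OC)c2C(=O)[C@@H]1C(=O)OC
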